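A leftover opened the meeting. The kineticist noted that after 0.250 min the L unspent in the oak run is 42.6% of its charge, while in the larch run, with the same charge of E, it is 26.9%, less than in oak. Oak reaches 26.3% at twice that time. She argued that a first-order loss of L, with c_E steady, leaves the same fraction at the same time, which these readings do not show, so she took the loss as going roughly with the square of c_L.

| setting | ash | oak | larch | cedar | red | amber | teal | grey |
|---|---|---|---|---|---|---|---|---|
| L | 36 mM | 24 mM | 54 mM | 36 mM | 36 mM | 36 mM | 36 mM | 36 mM |
| E | 64.8 mM | 64.8 mM | 64.8 mM | 97 mM | 64.8 mM | 64.8 mM | 64.8 mM | 64.8 mM (fed, over 3.20 min) |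
| remark | run made earlier | run made earlier | run made earlier | run made earlier | one stirred flow tank at steady state, fed with the mixture as stated, mean residence time 4.0 min | a closed flask charged with all of it at once and left for 4.0 min | a single well-mixed tank run continuously and read at steady state, 12.0 min in it on average | all but E at the start; E goes in evenly over 3.20 min, the run ends at 4.0 min |
| time |  |  |  |  |  | 4.0 min |  | 4.0 min |

- ash (time / min: D / %, Z / %): 0.833: 60.7, 24.9; 1.50: 62.5, 33.7; 2.50: 62.2, 37.3; 3.00: 59.0, 39.2; 4.00: 59.9, 41.5
- oak (time / min: D / %, Z / %): 0.250: 50.3, 7.1; 0.500: 60.5, 13.2; 0.833: 60.8, 19.9; 1.50: 63.8, 28.7; 3.00: 63.3, 33.2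
- larch (time / min: D / %, Z / %): 0.250: 57.8, 15.3; 0.500: 60.6, 25.7; 0.833: 57.1, 28.8; 1.50: 56.3, 40.4; 3.00: 55.5, 43.6
- cedar (time / min: D / %, Z / %): 0.667: 66.4, 23.1; 1.33: 67.6, 27.5; 2.00: 64.9, 33.5; 2.50: 64.6, 34.2; 3.00: 66.0, 34.2

(standard deviation of a reading: 1 percentage point)

- in percentages every species weighs as the L in it: one Z counts as two
- the stated concentrations are those of everything mixed, before any reaction; amounts are the same in each set-up
- steps that have been proposed: L + E -> D; L + D -> Z
- the feed brings no volume worth counting
- the earlier runs were made in a closed, stirred flask

- the set-up with the highest share of D in all that became D or Z, at the outlet or at the end ("none" if the first two lie within 2 percentage points) (red / amber / teal / grey / none)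
- share of D in all that became D or Z, at the outlet or at the end, red
- share of D in all that became D or Z, at the outlet or at the end, amber
- share of D in all that became D or Z, at the outlet or at the end, teal
- share of D in all that became D or Z, at the outlet or at the end, grey

The analyst then read the attack on D from the larch run. Between 0.250 min and 0.500 min, Z forms at 11.2 mM min⁻¹, with c_L near 11.0 mM and c_D near 32.0 mM. That gives the attack constant, the rate of Z per unit of c_L and of c_D, a second-order rate constant, as the reading 0.534 M⁻¹ s⁻¹.

The process chemist carried this into a tank. At steady state, the Z at the outlet is made over the mean residence time τ, so c_Z/c_D equals the attack constant times c_L times τ. A Z counts two in percentages, so Z percent over D percent is twice that product, and the share of D, the selectivity, is one over one plus this ratio.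

She added that, at like c_E in the two tanks, a loss going with the square of c_L makes c_L fall roughly as the root of τ, so from red to teal c_L drops by a factor of about 1.73, and c_L·τ rises by the same factor. Her reckoning therefore put teal below red, since teal's mean residence time is longer. The chair observed that amber repeats the ash run, whose last reading gives a share of 59.1%.

The forecast named amber as best, with red 41%, amber 59%, teal 29.5% and grey 36%, on this ground: “So high L favours D, and anything that holds L low hurts.”

The flask gives amber as best, at 59.4%, with red at 42.2% and grey at 40.4%.

    L + E → D, rate k1*[L]^2*[E]^0.5 (k = 14.6 M⁻¹·⁵ s⁻¹)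
    L + D → Z (k = 0.523 M⁻¹ s⁻¹)

The red tank holds c_L at 5.46 mM, and with the attack constant and the tank rule this gives a share of 41.7% for red. For teal, dividing red's c_L by the root factor gives 3.15 mM, the same rule gives 29.2%, and teal stands at 29.8%.

The data come from a simulation for substances that don't exist.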